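A straight line through the plateaus is the trap here, for it assumes that free base buys the same thing at any charge.

the same everywhere: electrophile 0.68 M; protonated nucleophile 0.884 M
- zeta: free base 0.29 M; run made earlier
- delta: free base 0.71 M; run made earlier
- gamma: free base 1.1 M; run made earlier
- east: free base 0.680 M; time 2.5 min
- south: free base 1.40 M; time 2.5 min
- south-east: free base 0.340 M; time 2.5 min

- zeta (time / s: electrophile / %, target / %): 10.0: 93, 8; 20.0: 89, 10; 50.0: 85, 13; 120: 86, 15
- delta (time / s: electrophile / %, target / %): 25.0: 84, 20; 50.0: 78, 21; 80.0: 76, 19; 120: 77, 23
- gamma (time / s: electrophile / %, target / %): 10.0: 83, 16; 20.0: 79, 21; 50.0: 73, 27; 120: 69, 35

(each reading ± 1.5 percentage points)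

- candidate steps: nucleophile + acid set free <-> protonated nucleophile; acid set free + free base <-> salt of the base; electrophile + nucleophile -> acid set free + target; 2 nucleophile -> self-condensation product

- part of the electrophile that has reacted at the end, east
- part of the electrophile that has reacted at the end, south
- part of the electrophile that has reacted at the end, south-east
- what raising the concentration of free base from its lowest to its highest value here does to the part of the electrophile that has reacted (changes below 5 percentage points count as none) (it rises / no change / it falls)

Averaging electrophile lost and target found at the last readings, I take plateaus of 14.5% in zeta, 23.0% in delta and 33.0% in gamma, and the line through the last two carries south to 40.7%. My objection is the count of acid: each protonated nucleophile that gives up its acid costs one free base, and each target made sets free an acid that costs another. So I define the base bill as the charge of protonated nucleophile plus the target made, which gamma's plateau puts at 1.11 M. Gamma's charge of 1.1 M about meets it, so gamma should already stand at the bend, while south's charge is more than the bill, and its extra 0.292 M should find no protonated nucleophile to free. I therefore put south near 33.0%, off the line. But that plateau is scattered; still, gamma's columns taken singly give bills of 1.09 M and 1.12 M, and the surplus stands.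

East and south-east lie below the bill, so there free base should be the limiting reagent and target should follow its charge. Yet target per free base is not constant, 0.340 in zeta against 0.220 in delta, so I scale each flask from its nearest run and get 22.0% for east and 17.0% for south-east.

The forecast gives 23% for east, 16% for south-east and 38% for south, a figure above mine, saying of south that “some saturation and more self-condensation are likely”, and its answer on raising the free base from its lowest to its highest value is it rises.

East gives 22.2%, south-east 15.3% and south 31.5%, and the answer on raising the free base from its lowest to its highest value is it rises, by 16 percentage points.

    nucleophile + acid set free ⇌ protonated nucleophile, settled at all times (K = 18000 M⁻¹)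
    acid set free + free base ⇌ salt of the base, settled at all times (K = 2.40 × 10⁵ M⁻¹)
    electrophile + nucleophile → acid set free + target (k = 0.0540 M⁻¹ s⁻¹)
    2 nucleophile → self-condensation product (k = 0.200 M⁻¹ s⁻¹)

South's bill comes to 1.10 M against 1.10 M of salt of the base, and 21.6% of its free base stands unspent. South stays low mainly because of self-condensation: with that step struck out, south gives 88.3%. The neighbour of south charged with 2.7 M of electrophile reaches 17.5%, so its bill is 1.36 M, which leaves 0.0432 M of its charge, and 0.0435 M of free base stands there.

The earlier runs and the new flask were generated by integration for an exercise, and the scatter is random.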